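**Plan**

- Retrosynthesis: the side chain (C1' is the CH2 on butenolide C5) is cut between the hydroxymethyl-bearing olefinic carbon C3' and the allylic CH2 C4'. Fragment 1 is the C16 homoallylic Grignard reagent 8 from dihydro-β-ionone; fragment 2 is the alkynyl diol 22, traced back through a butenolide and an α-hydroxy ketone to methyl (R)-glycidate.
- Enabling feature: the butenolide ring oxygen O1 sits on C5, and C5 is one CH2 (C1') away from the olefinic CH C2'. With the lactone reduced to the (Z)-ene-1,4-diol, this oxygen is a free homopropargylic alkoxide towards a C2'≡C3' alkyne. It steers an iron-catalysed syn-carbomagnesiation that forms the C3'–C4' bond and the (2'Z)-trisubstituted alkene in one event.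
- Forward order: the cyclohexene ring is bought in. Fragment 1 is made by alkyne formation, methylalumination/oxirane opening, bromination and magnesium insertion. The butenolide ring is built early (epoxide opening, Weinreb ketone synthesis, ylide lactonisation), opened by reduction, reclosed by oxidative lactonisation after the fragments are joined, and the two protecting groups are then removed.
- Stereochemistry: C5 (R) comes from methyl (R)-glycidate and no bond to it is ever broken. The (6'E) alkene comes from syn-methylalumination, the (2'Z) alkene from syn-carbomagnesiation, and the cis geometry needed for relactonisation is stored by the butenolide ring before reduction.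

Key step: step 11

Assumption: compounds 1, 9, 10, 13 and 14 and the ylide Ph3P=C=C=O are taken as purchasable.

**Route**

Step 1
Reactants: 1 dihydro-β-ionone
Product: 3 2-(but-3-yn-1-yl)-1,3,3-trimethylcyclohex-1-ene, via enol phosphate 2 (not isolated)
Conditions: LiN(i-Pr)2 (1.05 equiv), THF, −78 °C; ClP(O)(OEt)2, −78 °C → rt; LiN(i-Pr)2 (2.3 equiv), −78 °C → rt; aq. NH4Cl
Reagents that add atoms: none
Why: Kinetic deprotonation of the methyl ketone at the methyl group, O-phosphorylation and base-induced elimination of the enol phosphate should give the terminal alkyne (enol phosphate elimination), the tetrasubstituted ring alkene being inert.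

Step 2
Reactants: 3 2-(but-3-yn-1-yl)-1,3,3-trimethylcyclohex-1-ene
Product: 6 (3E)-4-methyl-6-(2,6,6-trimethylcyclohex-1-en-1-yl)hex-3-en-1-ol, via alkenylalane 4 (not isolated), via lithium alanate 5 (not isolated)
Conditions: Me3Al (2 equiv), Cp2ZrCl2 (0.25 equiv), CH2Cl2, rt; volatiles removed; n-BuLi, hexane/THF, −78 → 0 °C; oxirane, 0 °C → rt; aq. HCl
Reagents that add atoms: trimethylaluminium, C[Al](C)C; oxirane, C1CO1
Why: Zirconium-catalysed syn-methylalumination (Negishi carboalumination) places methyl on the internal carbon and aluminium cis to it on the terminal carbon, and the alkenyl group of the derived alanate opens oxirane with retention, which sets the (E)-trisubstituted alkene.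

Step 3
Reactants: 6 (3E)-4-methyl-6-(2,6,6-trimethylcyclohex-1-en-1-yl)hex-3-en-1-ol
Product: 7 2-[(3E)-6-bromo-3-methylhex-3-en-1-yl]-1,3,3-trimethylcyclohex-1-ene
Conditions: CBr4, PPh3, CH2Cl2, 0 °C
Reagents that add atoms: carbon tetrabromide, BrC(Br)(Br)Br
Why: Appel bromination of the primary homoallylic alcohol proceeds by SN2 displacement of the oxyphosphonium group and leaves both alkenes untouched.

Step 4
Reactants: 7 2-[(3E)-6-bromo-3-methylhex-3-en-1-yl]-1,3,3-trimethylcyclohex-1-ene
Product: 8 [(3E)-4-methyl-6-(2,6,6-trimethylcyclohex-1-en-1-yl)hex-3-en-1-yl]magnesium bromide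
Conditions: Mg turnings (I2-activated), THF, rt → 40 °C; used as titrated solution
Reagents that add atoms: magnesium, [Mg]
Why: Magnesium inserts into the primary C–Br bond (Grignard formation), and the homoallyl/cyclopropylcarbinyl equilibration that could scramble the alkene geometry is slow for the organomagnesium species at this temperature.

Step 5
Reactants: 9 4-methoxybenzyl alcohol; 10 tributyl(iodomethyl)stannane
Product: 12 tributyl{[(4-methoxybenzyl)oxy]methyl}stannane, via sodium alkoxide 11 (not isolated)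
Conditions: NaH, THF/DMF, 0 °C; then 10, rt
Reagents that add atoms: none
Why: Williamson ether synthesis, in which the alkoxide displaces the primary iodide next to tin by SN2.

Step 6
Reactants: 13 tert-butyldimethyl(prop-2-yn-1-yloxy)silane; 14 methyl (2R)-oxirane-2-carboxylate
Product: 16 methyl (2R)-6-[(tert-butyldimethylsilyl)oxy]-2-hydroxyhex-4-ynoate, via lithium acetylide 15 (not isolated)
Conditions: 13, n-BuLi, THF, −78 °C; BF3·OEt2, −78 °C; then 14, −78 °C; sat. aq. NH4Cl
Reagents that add atoms: none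
Why: BF3-promoted opening of the epoxide by the lithium acetylide (Yamaguchi-type alkynylation) should occur at the unsubstituted ring carbon, so the glycidate stereocentre is untouched and becomes the (R)-carbinol, while the ester is not attacked at −78 °C.

Step 7
Reactants: 16 methyl (2R)-6-[(tert-butyldimethylsilyl)oxy]-2-hydroxyhex-4-ynoate
Product: 17 (2R)-6-[(tert-butyldimethylsilyl)oxy]-2-hydroxy-N-methoxy-N-methylhex-4-ynamide
Conditions: MeNH(OMe)·HCl (3 equiv), i-PrMgCl (6.5 equiv), THF, −20 → 0 °C; aq. NH4Cl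
Reagents that add atoms: N,O-dimethylhydroxylamine hydrochloride, CNOC.Cl
Why: Aminolysis of the methyl ester by the magnesium amide of N,O-dimethylhydroxylamine (Weinreb amide formation) is expected to proceed without protection of the neighbouring hydroxyl and without epimerisation.

Step 8
Reactants: 17 (2R)-6-[(tert-butyldimethylsilyl)oxy]-2-hydroxy-N-methoxy-N-methylhex-4-ynamide; 12 tributyl{[(4-methoxybenzyl)oxy]methyl}stannane
Product: 19 (3R)-7-[(tert-butyldimethylsilyl)oxy]-3-hydroxy-1-[(4-methoxybenzyl)oxy]hept-5-yn-2-one, via alkoxymethyllithium 18 (not isolated)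
Conditions: 12 (2.6 equiv), n-BuLi (2.5 equiv), THF, −78 °C; then 17, −78 → −40 °C; sat. aq. NH4Cl
Reagents that add atoms: none
Why: Tin–lithium exchange gives the α-alkoxymethyllithium, whose addition to the amide stops at the chelated tetrahedral intermediate and releases the ketone on work-up (Weinreb ketone synthesis), the first equivalent serving only to deprotonate the hydroxyl.

Step 9
Reactants: 19 (3R)-7-[(tert-butyldimethylsilyl)oxy]-3-hydroxy-1-[(4-methoxybenzyl)oxy]hept-5-yn-2-one
Product: 21 (5R)-5-{4-[(tert-butyldimethylsilyl)oxy]but-2-yn-1-yl}-4-{[(4-methoxybenzyl)oxy]methyl}furan-2(5H)-one, via ester ylide 20 (not isolated)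
Conditions: Ph3P=C=C=O, toluene, 80 °C
Reagents that add atoms: (triphenylphosphoranylidene)ketene, O=C=C=P(c1ccccc1)(c1ccccc1)c1ccccc1
Why: The hydroxyl adds to the cumulated ylide (Bestmann ylide) and the resulting ester ylide closes the five-membered butenolide ring by intramolecular Wittig olefination of the adjacent ketone, the ring fixing the cis relation of C5 and the carbonyl carbon.

Step 10
Reactants: 21 (5R)-5-{4-[(tert-butyldimethylsilyl)oxy]but-2-yn-1-yl}-4-{[(4-methoxybenzyl)oxy]methyl}furan-2(5H)-one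
Product: 22 (2Z,4R)-8-[(tert-butyldimethylsilyl)oxy]-3-{[(4-methoxybenzyl)oxy]methyl}oct-2-en-6-yne-1,4-diol
Conditions: i-Bu2AlH (3.5 equiv), CH2Cl2, −78 → −20 °C; aq. potassium sodium tartrate
Reagents that add atoms: none
Why: 1,2-Reduction of the unsaturated lactone by the aluminium hydride opens the ring to the (Z)-ene-1,4-diol, which masks the lactone against the Grignard reagent, frees the C4 hydroxyl as directing group and keeps the ring-derived Z geometry for reclosure.

Step 11
Reactants: 22 (2Z,4R)-8-[(tert-butyldimethylsilyl)oxy]-3-{[(4-methoxybenzyl)oxy]methyl}oct-2-en-6-yne-1,4-diol; 8 [(3E)-4-methyl-6-(2,6,6-trimethylcyclohex-1-en-1-yl)hex-3-en-1-yl]magnesium bromide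
Product: 25 (2Z,4R,6Z,10E)-7-{[(tert-butyldimethylsilyl)oxy]methyl}-3-{[(4-methoxybenzyl)oxy]methyl}-11-methyl-13-(2,6,6-trimethylcyclohex-1-en-1-yl)trideca-2,6,10-triene-1,4-diol, via dialkoxide 23 (not isolated), via alkenylmagnesium 24 (not isolated)
Conditions: MeMgBr (1.95 equiv), THF, 0 °C; Fe(acac)3 (20 mol%), dppe (20 mol%); 8 (2.5 equiv), −20 → 0 °C; sat. aq. NH4Cl
Reagents that add atoms: none
Why: Deprotonation gives dialkoxide 23, whose C4 alkoxide (the future lactone oxygen) binds a reduced alkyl-iron species formed from Fe(acac)3 and 8 and delivers it across the C6≡C7 triple bond, iron going to the proximal carbon C6 and the alkyl group to the distal carbon C7 on the same face; exchange with further 8 releases the alkenylmagnesium chelate 24, and protonation on work-up replaces magnesium by hydrogen with retention. The closest known reaction type is the iron-catalysed, alkoxide-directed syn-carbomagnesiation of homopropargylic alcohols with alkyl Grignard reagents. No ring of the product is closed; the only ring involved is the transient five-membered metallacycle (O, C4, C5, C6, metal) that fixes the regiochemistry. No stereocentre is created and C4 is not touched; the syn addition places the new chain cis to the C6 hydrogen, so the CH2OTBS group ends cis to C5, which is the required 6Z geometry. The step needs regioselectivity for C7 over C6, secured by the homopropargylic alkoxide because the propargylic oxygen on the other side is masked as a poorly coordinating silyl ether. It also needs chemoselectivity over the allylic diol unit and the alkenes of 8, none of which is activated towards carbometalation, and the sub-stoichiometric MeMgBr is fully consumed as base before the catalyst is added so that no methyl transfer can compete.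

Step 12
Reactants: 25 (2Z,4R,6Z,10E)-7-{[(tert-butyldimethylsilyl)oxy]methyl}-3-{[(4-methoxybenzyl)oxy]methyl}-11-methyl-13-(2,6,6-trimethylcyclohex-1-en-1-yl)trideca-2,6,10-triene-1,4-diol
Product: 28 (5R)-5-[(2Z,6E)-3-{[(tert-butyldimethylsilyl)oxy]methyl}-7-methyl-9-(2,6,6-trimethylcyclohex-1-en-1-yl)nona-2,6-dien-1-yl]-4-{[(4-methoxybenzyl)oxy]methyl}furan-2(5H)-one, via hydroxy enal 26 (not isolated), via lactol 27 (not isolated)
Conditions: TEMPO (20 mol%), PhI(OAc)2 (2.5 equiv), CH2Cl2, rt
Reagents that add atoms: none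
Why: Oxoammonium oxidation is selective for the primary allylic alcohol, the (Z)-hydroxy enal closes to the lactol and this is oxidised on to the butenolide (oxidative lactonisation of a 1,4-diol) without any base that could epimerise C5.

Step 13
Reactants: 28 (5R)-5-[(2Z,6E)-3-{[(tert-butyldimethylsilyl)oxy]methyl}-7-methyl-9-(2,6,6-trimethylcyclohex-1-en-1-yl)nona-2,6-dien-1-yl]-4-{[(4-methoxybenzyl)oxy]methyl}furan-2(5H)-one
Product: 29 (5R)-5-[(2Z,6E)-3-{[(tert-butyldimethylsilyl)oxy]methyl}-7-methyl-9-(2,6,6-trimethylcyclohex-1-en-1-yl)nona-2,6-dien-1-yl]-4-(hydroxymethyl)furan-2(5H)-one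
Conditions: DDQ, CH2Cl2/pH 7 buffer, 0 °C
Reagents that add atoms: none
Why: Oxidative cleavage of the 4-methoxybenzyl ether by DDQ through the benzylic oxocarbenium ion and its hydrolysis is done while the electron-rich allylic oxygen is still silylated, so that only the electron-poor hydroxymethyl group is set free in the presence of the oxidant.

Step 14
Reactants: 29 (5R)-5-[(2Z,6E)-3-{[(tert-butyldimethylsilyl)oxy]methyl}-7-methyl-9-(2,6,6-trimethylcyclohex-1-en-1-yl)nona-2,6-dien-1-yl]-4-(hydroxymethyl)furan-2(5H)-one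
Product: 30 (6Z)-neomanoalide
Conditions: HF·pyridine, pyridine/THF, 0 °C → rt
Reagents that add atoms: none
Why: Fluoride cleavage of the primary silyl ether under buffered, weakly acidic conditions should neither epimerise the γ-stereocentre of the butenolide nor ionise the allylic alcohols.

**Compound list**

1 | dihydro-β-ionone, 4-(2,6,6-trimethylcyclohex-1-en-1-yl)butan-2-one | CC1=C(CCC(C)=O)C(C)(C)CCC1 | starting material
2 | diethyl 4-(2,6,6-trimethylcyclohex-1-en-1-yl)but-1-en-2-yl phosphate | CC1=C(CCC(=C)OP(=O)(OCC)OCC)C(C)(C)CCC1 | intermediate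
3 | 2-(but-3-yn-1-yl)-1,3,3-trimethylcyclohex-1-ene | CC1=C(CCC#C)C(C)(C)CCC1 | intermediate
4 | dimethyl[(1E)-2-methyl-4-(2,6,6-trimethylcyclohex-1-en-1-yl)but-1-en-1-yl]alane | CC1=C(CC/C(C)=C/[Al](C)C)C(C)(C)CCC1 | intermediate
5 | lithium butyl(dimethyl)[(1E)-2-methyl-4-(2,6,6-trimethylcyclohex-1-en-1-yl)but-1-en-1-yl]aluminate | [Li+].CC1=C(CC/C(C)=C/[Al-](C)(C)CCCC)C(C)(C)CCC1 | intermediate
6 | (3E)-4-methyl-6-(2,6,6-trimethylcyclohex-1-en-1-yl)hex-3-en-1-ol | CC1=C(CC/C(C)=C/CCO)C(C)(C)CCC1 | intermediate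
7 | 2-[(3E)-6-bromo-3-methylhex-3-en-1-yl]-1,3,3-trimethylcyclohex-1-ene | CC1=C(CC/C(C)=C/CCBr)C(C)(C)CCC1 | intermediate
8 | [(3E)-4-methyl-6-(2,6,6-trimethylcyclohex-1-en-1-yl)hex-3-en-1-yl]magnesium bromide | CC1=C(CC/C(C)=C/CC[Mg]Br)C(C)(C)CCC1 | intermediate
9 | 4-methoxybenzyl alcohol | COc1ccc(CO)cc1 | starting material
10 | tributyl(iodomethyl)stannane | CCCC[Sn](CCCC)(CCCC)CI | starting material
11 | sodium 4-methoxybenzyl oxide | [Na+].COc1ccc(C[O-])cc1 | intermediate
12 | tributyl{[(4-methoxybenzyl)oxy]methyl}stannane | CCCC[Sn](CCCC)(CCCC)COCc1ccc(OC)cc1 | intermediate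
13 | tert-butyldimethyl(prop-2-yn-1-yloxy)silane | C#CCO[Si](C)(C)C(C)(C)C | starting material
14 | methyl (2R)-oxirane-2-carboxylate, methyl (R)-glycidate | COC(=O)[C@H]1CO1 | starting material
15 | {3-[(tert-butyldimethylsilyl)oxy]prop-1-yn-1-yl}lithium | [Li]C#CCO[Si](C)(C)C(C)(C)C | intermediate
16 | methyl (2R)-6-[(tert-butyldimethylsilyl)oxy]-2-hydroxyhex-4-ynoate | CC(C)(C)[Si](C)(C)OCC#CC[C@@H](O)C(=O)OC | intermediate
17 | (2R)-6-[(tert-butyldimethylsilyl)oxy]-2-hydroxy-N-methoxy-N-methylhex-4-ynamide | CC(C)(C)[Si](C)(C)OCC#CC[C@@H](O)C(=O)N(C)OC | intermediate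
18 | {[(4-methoxybenzyl)oxy]methyl}lithium | [Li]COCc1ccc(OC)cc1 | intermediate
19 | (3R)-7-[(tert-butyldimethylsilyl)oxy]-3-hydroxy-1-[(4-methoxybenzyl)oxy]hept-5-yn-2-one | CC(C)(C)[Si](C)(C)OCC#CC[C@@H](O)C(=O)COCc1ccc(OC)cc1 | intermediate
20 | (3R)-7-[(tert-butyldimethylsilyl)oxy]-1-[(4-methoxybenzyl)oxy]-2-oxohept-5-yn-3-yl (triphenylphosphoranylidene)acetate | CC(C)(C)[Si](C)(C)OCC#CC[C@@H](OC(=O)C=P(c1ccccc1)(c1ccccc1)c1ccccc1)C(=O)COCc1ccc(OC)cc1 | intermediate
21 | (5R)-5-{4-[(tert-butyldimethylsilyl)oxy]but-2-yn-1-yl}-4-{[(4-methoxybenzyl)oxy]methyl}furan-2(5H)-one | CC(C)(C)[Si](C)(C)OCC#CC[C@H]1OC(=O)C=C1COCc1ccc(OC)cc1 | intermediate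
22 | (2Z,4R)-8-[(tert-butyldimethylsilyl)oxy]-3-{[(4-methoxybenzyl)oxy]methyl}oct-2-en-6-yne-1,4-diol | CC(C)(C)[Si](C)(C)OCC#CC[C@@H](O)/C(COCc1ccc(OC)cc1)=C\CO | intermediate
23 | bis(bromomagnesium) 1,4-dialkoxide of 22 | CC(C)(C)[Si](C)(C)OCC#CC[C@@H](O[Mg]Br)/C(COCc1ccc(OC)cc1)=C\CO[Mg]Br | intermediate
24 | C6-bromomagnesio alkene from syn addition of 8 to 23 (new chain on C7 cis to magnesium on C6; both alkoxides as bromomagnesium salts) | CC1=C(CC/C(C)=C/CC/C(CO[Si](C)(C)C(C)(C)C)=C(\[Mg]Br)C[C@@H](O[Mg]Br)/C(COCc2ccc(OC)cc2)=C\CO[Mg]Br)C(C)(C)CCC1 | intermediate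
25 | (2Z,4R,6Z,10E)-7-{[(tert-butyldimethylsilyl)oxy]methyl}-3-{[(4-methoxybenzyl)oxy]methyl}-11-methyl-13-(2,6,6-trimethylcyclohex-1-en-1-yl)trideca-2,6,10-triene-1,4-diol | CC1=C(CC/C(C)=C/CC/C(CO[Si](C)(C)C(C)(C)C)=C/C[C@@H](O)/C(COCc2ccc(OC)cc2)=C\CO)C(C)(C)CCC1 | intermediate
26 | (2Z,4R,6Z,10E)-7-{[(tert-butyldimethylsilyl)oxy]methyl}-4-hydroxy-3-{[(4-methoxybenzyl)oxy]methyl}-11-methyl-13-(2,6,6-trimethylcyclohex-1-en-1-yl)trideca-2,6,10-trienal | CC1=C(CC/C(C)=C/CC/C(CO[Si](C)(C)C(C)(C)C)=C/C[C@@H](O)/C(COCc2ccc(OC)cc2)=C\C=O)C(C)(C)CCC1 | intermediate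
27 | (5R)-5-[(2Z,6E)-3-{[(tert-butyldimethylsilyl)oxy]methyl}-7-methyl-9-(2,6,6-trimethylcyclohex-1-en-1-yl)nona-2,6-dien-1-yl]-4-{[(4-methoxybenzyl)oxy]methyl}-2,5-dihydrofuran-2-ol (both configurations at C2) | CC1=C(CC/C(C)=C/CC/C(CO[Si](C)(C)C(C)(C)C)=C/C[C@H]2OC(O)C=C2COCc3ccc(OC)cc3)C(C)(C)CCC1 | intermediate
28 | (5R)-5-[(2Z,6E)-3-{[(tert-butyldimethylsilyl)oxy]methyl}-7-methyl-9-(2,6,6-trimethylcyclohex-1-en-1-yl)nona-2,6-dien-1-yl]-4-{[(4-methoxybenzyl)oxy]methyl}furan-2(5H)-one | CC1=C(CC/C(C)=C/CC/C(CO[Si](C)(C)C(C)(C)C)=C/C[C@H]2OC(=O)C=C2COCc3ccc(OC)cc3)C(C)(C)CCC1 | intermediate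
29 | (5R)-5-[(2Z,6E)-3-{[(tert-butyldimethylsilyl)oxy]methyl}-7-methyl-9-(2,6,6-trimethylcyclohex-1-en-1-yl)nona-2,6-dien-1-yl]-4-(hydroxymethyl)furan-2(5H)-one | CC1=C(CC/C(C)=C/CC/C(CO[Si](C)(C)C(C)(C)C)=C/C[C@H]2OC(=O)C=C2CO)C(C)(C)CCC1 | intermediate
30 | (6Z)-neomanoalide, (5R)-4-(hydroxymethyl)-5-[(2Z,6E)-3-(hydroxymethyl)-7-methyl-9-(2,6,6-trimethylcyclohex-1-en-1-yl)nona-2,6-dien-1-yl]furan-2(5H)-one | CC1=C(CC/C(C)=C/CC/C(=C/C[C@H]2OC(=O)C=C2CO)CO)C(C)(C)CCC1 | target

**Step count and risks**

Total step count: 14. Longest linear sequence: 9 steps (steps 6 to 14, from 13 and 14).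

Steps most likely to fail:

Step 11. The alkyl-iron intermediate could undergo β-hydride elimination, which would turn the carbometalation into a hydrometalation and consume 8. Regiocontrol could also erode if the silyl ether oxygen competes as a ligand, and the silyloxy group could be lost by SN2′ substitution to an allene. The fallback sets out from butenolide 21 and Grignard reagent 8 and comes back to the route at 28, so that steps 10 to 12 are not needed. Palladium-catalysed syn-hydrostannation of 21 (Bu3SnH, Pd(PPh3)2Cl2, THF) should place tin mainly on the alkyne carbon next to the CH2OTBS group and give the (E)-alkenylstannane F1. Iododestannylation (I2, CH2Cl2, 0 °C) with retention would give the alkenyl iodide F2. Transmetalation of 8 with ZnBr2 would give the alkylzinc bromide F3, and a base-free Negishi coupling of F2 with F3 (Pd(dppf)Cl2, THF, rt) would form the same C–C bond with retention of the alkene geometry and deliver 28.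

Step 12. The lactol could dehydrate to a furan under the acetic acid that is released, in competition with its oxidation. The hydroxy enal could also isomerise from Z to E before it cyclises, or the secondary allylic alcohol could be oxidised. The fallback sets out from 25 and comes back at 28, and it avoids any free lactol. Both hydroxyls would be silylated (Et3SiCl, imidazole, DMF) to the bis(triethylsilyl) ether F4. Swern oxidation ((COCl)2, DMSO, Et3N, −78 → −30 °C) would convert the primary triethylsilyl ether directly into the (Z)-enal F5 while the secondary silyl ether stays. Pinnick oxidation (NaClO2, NaH2PO4, 2-methylbut-2-ene, t-BuOH/H2O) would give the (Z)-enoic acid F6. Mild acid (AcOH/THF/H2O) would then remove the secondary triethylsilyl group, and the freed hydroxy acid should lactonise to 28.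

Step 9. The α-hydroxy ketone could enolise under the basic ylide at 80 °C, with erosion of configuration at the carbinol carbon, or acylation of the hindered hydroxyl could be slow. The fallback sets out from 19 and comes back at 21. Esterification of 19 with diethylphosphonoacetic acid (DCC, DMAP, CH2Cl2, 0 °C) would give the phosphonoacetate F7. An intramolecular Horner–Wadsworth–Emmons reaction under Masamune–Roush conditions (LiCl, i-Pr2NEt, MeCN, 0 °C) would then close the butenolide ring of 21 at low temperature.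

Further compounds
F1 | step 11 | (5R)-5-[(2E)-4-[(tert-butyldimethylsilyl)oxy]-3-(tributylstannyl)but-2-en-1-yl]-4-{[(4-methoxybenzyl)oxy]methyl}furan-2(5H)-one | CCCC[Sn](CCCC)(CCCC)/C(CO[Si](C)(C)C(C)(C)C)=C/C[C@H]1OC(=O)C=C1COCc1ccc(OC)cc1
F2 | step 11 | (5R)-5-[(2E)-4-[(tert-butyldimethylsilyl)oxy]-3-iodobut-2-en-1-yl]-4-{[(4-methoxybenzyl)oxy]methyl}furan-2(5H)-one | I/C(CO[Si](C)(C)C(C)(C)C)=C/C[C@H]1OC(=O)C=C1COCc1ccc(OC)cc1
F3 | step 11 | [(3E)-4-methyl-6-(2,6,6-trimethylcyclohex-1-en-1-yl)hex-3-en-1-yl]zinc bromide | CC1=C(CC/C(C)=C/CC[Zn]Br)C(C)(C)CCC1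
F4 | step 12 | 1,4-bis(triethylsilyl) ether of 25 | CC1=C(CC/C(C)=C/CC/C(CO[Si](C)(C)C(C)(C)C)=C/C[C@@H](O[Si](CC)(CC)CC)/C(COCc2ccc(OC)cc2)=C\CO[Si](CC)(CC)CC)C(C)(C)CCC1
F5 | step 12 | (2Z,4R,6Z,10E)-7-{[(tert-butyldimethylsilyl)oxy]methyl}-3-{[(4-methoxybenzyl)oxy]methyl}-11-methyl-4-[(triethylsilyl)oxy]-13-(2,6,6-trimethylcyclohex-1-en-1-yl)trideca-2,6,10-trienal | CC1=C(CC/C(C)=C/CC/C(CO[Si](C)(C)C(C)(C)C)=C/C[C@@H](O[Si](CC)(CC)CC)/C(COCc2ccc(OC)cc2)=C\C=O)C(C)(C)CCC1
F6 | step 12 | (2Z,4R,6Z,10E)-7-{[(tert-butyldimethylsilyl)oxy]methyl}-3-{[(4-methoxybenzyl)oxy]methyl}-11-methyl-4-[(triethylsilyl)oxy]-13-(2,6,6-trimethylcyclohex-1-en-1-yl)trideca-2,6,10-trienoic acid | CC1=C(CC/C(C)=C/CC/C(CO[Si](C)(C)C(C)(C)C)=C/C[C@@H](O[Si](CC)(CC)CC)/C(COCc2ccc(OC)cc2)=C\C(=O)O)C(C)(C)CCC1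
F7 | step 9 | (3R)-7-[(tert-butyldimethylsilyl)oxy]-1-[(4-methoxybenzyl)oxy]-2-oxohept-5-yn-3-yl (diethoxyphosphoryl)acetate | CC(C)(C)[Si](C)(C)OCC#CC[C@@H](OC(=O)CP(=O)(OCC)OCC)C(=O)COCc1ccc(OC)cc1
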